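**Plan**

- Ring numbering of the target: C1(=O), C2(OAc), C3(aryl), C4(=O), C5(H), C6(aryl). The retrosynthesis first removes the acetyl group and the two phenol-masking benzyl groups, then the C2–O bond (through the oxirane across C2–C3).
- The ring that is left consists of two identical aryl-C / C=O / CH triads, C3–C4–C5 and C6–C1–C2, joined head to tail. Cutting C2–C3 and C5–C6 therefore gives two molecules of one 1-arylpropane-1,2-dione.
- Forward: O-benzylation and Riley oxidation of 4'-hydroxypropiophenone give the diketone, and its base-induced double aldol condensation closes the quinone ring, the only ring made in the route.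
- One of the two equivalent C–H alkenes is then epoxidised and the oxirane isomerised to the C2 hydroxyl; O-acetylation and debenzylation finish the synthesis.
- Stereochemistry: the target has no stereocentre. The carbinol and oxirane centres that appear in transit form without control and are all erased.

Key step: step 3

Remark: intermediates 5, 6 and 8 are racemates or diastereomer mixtures whose stereocentres are destroyed again, so their SMILES are written without configuration (the oxirane of 8 is necessarily cis-fused).

**Step 1**
Reactants: 1 4'-hydroxypropiophenone; 2 benzyl bromide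
Product: 3 1-(4-benzyloxyphenyl)propan-1-one
Conditions: K2CO3, acetone, reflux
Reagents that add atoms: benzyl bromide (2), BrCc1ccccc1
Why: Williamson ether synthesis, in which the phenoxide of the para-acylphenol displaces bromide from the benzylic halide by SN2 and the ketone is left untouched.

**Step 2**
Reactants: 3 1-(4-benzyloxyphenyl)propan-1-one
Product: 4 1-(4-benzyloxyphenyl)propane-1,2-dione
Conditions: SeO2 (1.2 equiv), 1,4-dioxane/H2O, reflux
Reagents that add atoms: selenium dioxide, O=[Se]=O
Why: Riley oxidation, in which SeO2 attacks the enol of the aryl ethyl ketone at its only enolisable carbon (the CH2 group) and the selenium ester collapses to the 1,2-diketone with loss of selenium and water, a conversion established for propiophenones and tolerated by an aryl benzyl ether.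

**Step 3**
Reactants: 4 1-(4-benzyloxyphenyl)propane-1,2-dione (two molecules)
Product: 7 2,5-bis(4-benzyloxyphenyl)-1,4-benzoquinone, via acyclic aldol adduct 5 (not isolated), via cyclic bis-aldol diol 6 (not isolated)
Conditions: NaOH (1 M aq., substoichiometric), EtOH/THF, 0 °C → rt, N2; then AcOH
Reagents that add atoms: none
Why: Hydroxide reversibly forms the methyl enolate of 4, which adds to the aroyl carbonyl of a second molecule to give aldol 5; the methyl ketone of 5 then enolises and closes onto the remaining aroyl carbonyl to give diol 6, and two E1cB dehydrations across the C(OH)Ar–CH2–C=O units deliver the quinone at the right oxidation level without any oxidant. The closest known reaction is the alkali-induced self-condensation of biacetyl to 2,5-dimethyl-1,4-benzoquinone and of 1-phenylpropane-1,2-dione to 2,5-diphenyl-1,4-benzoquinone, a double aldol condensation. The single ring closes by a 6-(enolendo)-exo-trig aldol addition, a favoured mode, because the enolate carbon and its carbonyl carbon both lie in the new ring. No stereocentre survives, since the carbinol centres of 5 and 6 are removed by dehydration. The step needs attack at the aroyl and not the acetyl carbonyl together with head-to-tail pairing, and reversibility secures both: an adduct at the acetyl carbonyl keeps no methyl ketone with which to close a six-membered ring and reverts by retro-aldol, closure of 5 onto its internal ketone would be a disfavoured 5-(enolendo)-exo-trig process, and only diol 6 can lose two waters irreversibly to the conjugated, sparingly soluble quinone. The benzyl ethers are inert to alkali and keep the phenols from forming phenoxides that would deactivate the aroyl carbonyls.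

**Step 4**
Reactants: 7 2,5-bis(4-benzyloxyphenyl)-1,4-benzoquinone
Product: 8 1,4-bis(4-benzyloxyphenyl)-7-oxabicyclo[4.1.0]hept-3-ene-2,5-dione (the mono-epoxide of 7)
Conditions: H2O2 (30% aq., 1.1 equiv), Na2CO3, THF/H2O, 0 °C
Reagents that add atoms: hydrogen peroxide, OO
Why: Weitz–Scheffer nucleophilic epoxidation, in which hydroperoxide anion adds to the unsubstituted carbon of one enedione C=C and the enolate closes the oxirane; the two alkenes of 7 are equivalent, so one constitutional mono-epoxide should form, its two stereocentres arising as a racemate with the cis fusion that the three-membered ring enforces.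

**Step 5**
Reactants: 8 1,4-bis(4-benzyloxyphenyl)-7-oxabicyclo[4.1.0]hept-3-ene-2,5-dione
Product: 9 2-hydroxy-3,6-bis(4-benzyloxyphenyl)-1,4-benzoquinone
Conditions: NaOH (1 M aq.), THF, 0 °C → rt, Ar; then 1 M HCl
Reagents that add atoms: none
Why: Base-induced isomerisation of an α,β-epoxy ketone to its diosphenol (the quinone-epoxide to hydroxyquinone rearrangement known for 2-methyl-1,4-naphthoquinone oxide), in which the oxirane C–H next to the carbonyl is removed with opening of the C–O bond at the aryl-bearing carbon; the oxygen must stay on the carbon that carried the only hydrogen, the product is held as its stable vinylogous carboxylate until acidification, and both stereocentres disappear.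

**Step 6**
Reactants: 9 2-hydroxy-3,6-bis(4-benzyloxyphenyl)-1,4-benzoquinone
Product: 10 2-acetoxy-3,6-bis(4-benzyloxyphenyl)-1,4-benzoquinone
Conditions: Ac2O, pyridine, CH2Cl2, 0 °C; cold dilute HCl work-up
Reagents that add atoms: acetic anhydride, CC(=O)OC(C)=O
Why: O-acylation of the acidic quinone hydroxyl (a vinylogous carboxylic acid) with acetic anhydride and pyridine, as used for other hydroxyquinones, with no competing site because both phenols are benzyl ethers.

**Step 7**
Reactants: 10 2-acetoxy-3,6-bis(4-benzyloxyphenyl)-1,4-benzoquinone
Product: 11 2-acetoxy-3,6-bis(4-hydroxyphenyl)-1,4-benzoquinone (neonambiquinone A)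
Conditions: BCl3 (1 M in CH2Cl2), C6HMe5, CH2Cl2, −78 °C; then cold pH 7 phosphate buffer
Reagents that add atoms: none
Why: Lewis-acid cleavage of aryl benzyl ethers by BCl3 with pentamethylbenzene as a non-basic benzyl-cation scavenger, a low-temperature debenzylation that involves neither hydrogen nor a nucleophile and is known to spare esters, so the quinone and its enol acetate should persist.

**Compound list**

1 | 4'-hydroxypropiophenone | CCC(=O)c1ccc(O)cc1 | starting material
2 | benzyl bromide | BrCc1ccccc1 | starting material
3 | 1-(4-benzyloxyphenyl)propan-1-one | CCC(=O)c1ccc(OCc2ccccc2)cc1 | intermediate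
4 | 1-(4-benzyloxyphenyl)propane-1,2-dione | CC(=O)C(=O)c1ccc(OCc2ccccc2)cc1 | intermediate
5 | 4-hydroxy-1,4-bis(4-benzyloxyphenyl)hexane-1,2,5-trione (acyclic aldol adduct, racemic) | CC(=O)C(O)(CC(=O)C(=O)c1ccc(OCc2ccccc2)cc1)c1ccc(OCc2ccccc2)cc1 | intermediate
6 | 2,5-dihydroxy-2,5-bis(4-benzyloxyphenyl)cyclohexane-1,4-dione (cyclic bis-aldol diol, diastereomer mixture) | O=C1CC(O)(c2ccc(OCc3ccccc3)cc2)C(=O)CC1(O)c1ccc(OCc2ccccc2)cc1 | intermediate
7 | 2,5-bis(4-benzyloxyphenyl)-1,4-benzoquinone | O=C1C=C(c2ccc(OCc3ccccc3)cc2)C(=O)C=C1c1ccc(OCc2ccccc2)cc1 | intermediate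
8 | 1,4-bis(4-benzyloxyphenyl)-7-oxabicyclo[4.1.0]hept-3-ene-2,5-dione (racemic, cis-fused) | O=C1C=C(c2ccc(OCc3ccccc3)cc2)C(=O)C2OC12c1ccc(OCc2ccccc2)cc1 | intermediate
9 | 2-hydroxy-3,6-bis(4-benzyloxyphenyl)-1,4-benzoquinone | O=C1C(O)=C(c2ccc(OCc3ccccc3)cc2)C(=O)C=C1c1ccc(OCc2ccccc2)cc1 | intermediate
10 | 2-acetoxy-3,6-bis(4-benzyloxyphenyl)-1,4-benzoquinone | CC(=O)OC1=C(c2ccc(OCc3ccccc3)cc2)C(=O)C=C(c2ccc(OCc3ccccc3)cc2)C1=O | intermediate
11 | 2-acetoxy-3,6-bis(4-hydroxyphenyl)-1,4-benzoquinone (neonambiquinone A) | CC(=O)OC1=C(c2ccc(O)cc2)C(=O)C=C(c2ccc(O)cc2)C1=O | target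

**Step count**

Total step count: 7. Longest linear sequence: 7 steps (1 → 11).

**Steps most likely to fail**

Step 3. The productive aldol is slowed by the electron-releasing para-benzyloxy group, so hydroxide attack on the diketone (benzilic acid rearrangement) and conjugate addition of enolate or hydroxide to the quinone once formed may compete and lead to oligomers. The fallback leaves the condensation and builds the same quinone by cross-coupling. It sets out from benzyl bromide 2, which O-alkylates commercial 4-hydroxyphenylboronic acid pinacol ester (K2CO3, DMF) to give 2-(4-benzyloxyphenyl)-4,4,5,5-tetramethyl-1,3,2-dioxaborolane F1. Twofold Suzuki–Miyaura coupling of this with 1,4-dibromo-2,5-dimethoxybenzene (Pd(PPh3)4, a zerovalent palladium complex, aq. K2CO3, dioxane, 90 °C) should give 2,5-bis(4-benzyloxyphenyl)-1,4-dimethoxybenzene F2. Oxidative demethylation with (NH4)2Ce(NO3)6 in MeCN/H2O at 0 °C comes back to the route at quinone 7.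

Step 4. The remaining enedione of the mono-epoxide may be epoxidised a second time, and the oxirane may open in the flask so that the resulting hydroxyquinone is degraded by peroxide; the low solubility of 7 in the aqueous medium may also make conversion uneven. The fallback replaces the peroxide by an amine as the oxygen surrogate. It sets out from quinone 7, which undergoes oxidative conjugate amination with morpholine (EtOH/THF, O2, cat. Cu(OAc)2, rt) to give 2-(morpholin-4-yl)-3,6-bis(4-benzyloxyphenyl)-1,4-benzoquinone F3. Hydrolysis of this vinylogous amide (aq. H2SO4, dioxane, reflux) comes back to the route at hydroxyquinone 9, so that steps 4 and 5 are both bypassed.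

Step 7. The enol acetate is a vinylogous anhydride and may be lost by Lewis-acid activation or during the quench, and chloride or the arene scavenger may add to the boron-complexed quinone. The fallback is reductive instead of Lewis acidic. It sets out from acetate 10, which on hydrogenolysis (H2, Pd/C (palladium on carbon), EtOAc, rt) loses both benzyl groups and is reduced at the quinone to 2,5-dihydroxy-3,6-bis(4-hydroxyphenyl)phenyl acetate F4. Immediate re-oxidation of this hydroquinone with Ag2O in EtOAc, without base so that the acetyl group has no time to migrate, comes back to the route at target 11.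

**Further compounds**

F1 | step 3 | 2-(4-benzyloxyphenyl)-4,4,5,5-tetramethyl-1,3,2-dioxaborolane | CC1(C)OB(OC1(C)C)c1ccc(OCc2ccccc2)cc1
F2 | step 3 | 2,5-bis(4-benzyloxyphenyl)-1,4-dimethoxybenzene | COc1cc(-c2ccc(OCc3ccccc3)cc2)c(OC)cc1-c1ccc(OCc2ccccc2)cc1
F3 | step 4 | 2-(morpholin-4-yl)-3,6-bis(4-benzyloxyphenyl)-1,4-benzoquinone | O=C1C=C(c2ccc(OCc3ccccc3)cc2)C(=O)C(N2CCOCC2)=C1c1ccc(OCc2ccccc2)cc1
F4 | step 7 | 2,5-dihydroxy-3,6-bis(4-hydroxyphenyl)phenyl acetate | CC(=O)Oc1c(O)c(-c2ccc(O)cc2)cc(O)c1-c1ccc(O)cc1
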